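**Retrosynthetic overview**

1. The target is (2S)-naringenin (unit 1, unprimed and single-primed locants) joined through the oxygen on C6 of its ring A to C4''' of apigenin (unit 2, double- and triple-primed locants). The route rests on ring B of unit 2: the benzene C1'''–C6''' carries the acyl-level carbon C2'' on C1''' and the ether oxygen on C4''', para to each other. This ring maps onto a 5-carboxy-2-pyrone (C1''', C2''', C3''', C6''' and the future C2'') and an aryl ethynyl ether (C4''', C5''').
2. Disconnections: (a) C3'''–C4''' and C5'''–C6''' by (4+2) cycloaddition of methyl coumalate with the ethynyl ether of the ring A phenol, with loss of CO2; (b) ring C of the flavone by Claisen condensation of the resulting benzoate with a phloroacetophenone ether and cyclodehydration; (c) C2–C1' of the flavanone by enantioselective rhodium-catalysed 1,4-addition of an arylboronic acid to a chromone built on ring A (C4a–C4 by iodination and Stille acetylation, C2 from an amide acetal).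
3. Ring order: ring B of unit 2 (step 5), ring C of unit 2 (steps 7 and 8), ring C of unit 1 (step 11), stereocentre C2 (step 12), then global debenzylation (step 13).
4. Protecting groups: benzyl on every phenol that stays masked to the end; one MOM group on the ring A oxygen para to the ynol oxygen. The MOM group falls in the acid step that closes the flavone and so marks the oxygen that becomes O1 of the flavanone.

Key step: step 5

Assumption: the sense of induction in step 12 is assigned by analogy with (S)-BINAP and 2-cyclohexenone; it is to be confirmed on 21, and the (R)-ligand is to be used if the sense proves opposite.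

**Route**

Step 1
Reactants: 1 3,5-bis(benzyloxy)phenol
Product: 3 2,6-bis(benzyloxy)benzene-1,4-diol, via 2,6-bis(benzyloxy)-1,4-benzoquinone 2 (not isolated)
Conditions: K2[ON(SO3)2] (2.5 equiv), KH2PO4, acetone/H2O, 0 °C to rt; then Na2S2O4, EtOAc/H2O, rt, argon
Reagents that add atoms: dipotassium nitrosodisulfonate, [K+].[K+].[O]N(S(=O)(=O)[O-])S(=O)(=O)[O-]
Why: Teuber oxidation of a phenol with a free para position should give the para-quinone, the new oxygen entering only at the carbon between the two benzyloxy groups, and dithionite then reduces the quinone to the hydroquinone.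

Step 2
Reactants: 3 2,6-bis(benzyloxy)benzene-1,4-diol
Product: 4 2,6-bis(benzyloxy)-4-(methoxymethoxy)phenol
Conditions: MeOCH2Cl (1.0 equiv), i-Pr2NEt, CH2Cl2, −20 to 0 °C, argon
Reagents that add atoms: chloromethyl methyl ether, COCCl
Why: Williamson-type O-alkylation should take the C4 hydroxyl, which is unhindered and the more acidic of the two (a meta,meta'-dialkoxy phenol against an ortho,ortho'-dialkoxy phenol), and leave the hydroxyl flanked by the benzyloxy groups free.

Step 3
Reactants: 4 2,6-bis(benzyloxy)-4-(methoxymethoxy)phenol; 5 trichloroethylene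
Product: 6 1,3-bis(benzyloxy)-2-{[(E)-1,2-dichloroethenyl]oxy}-5-(methoxymethoxy)benzene
Conditions: K2CO3 (2 equiv), DMF, 70 °C, argon
Reagents that add atoms: none
Why: The base converts trichloroethylene into dichloroacetylene, to which the phenoxide adds in an anti sense, which should give the (E)-1,2-dichlorovinyl aryl ether (addition–protonation, the usual entry to ynol ethers).

Step 4
Reactants: 6 1,3-bis(benzyloxy)-2-{[(E)-1,2-dichloroethenyl]oxy}-5-(methoxymethoxy)benzene
Product: 7 1,3-bis(benzyloxy)-2-(ethynyloxy)-5-(methoxymethoxy)benzene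
Conditions: n-BuLi (2.3 equiv), THF, −78 °C; MeOH, −78 °C; used at once as a toluene solution
Reagents that add atoms: none
Why: Vinyl deprotonation with loss of chloride gives the chloroalkynyl ether, chlorine–lithium exchange gives the lithium aryloxyacetylide and protonation the terminal ynol ether (dichlorovinyl ether to alkynyl ether elimination); at −78 °C the vinyl C–H should react faster than ring or benzylic C–H bonds.

Step 5
Reactants: 7 1,3-bis(benzyloxy)-2-(ethynyloxy)-5-(methoxymethoxy)benzene; 8 methyl coumalate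
Product: 10 methyl 4-[2,6-bis(benzyloxy)-4-(methoxymethoxy)phenoxy]benzoate, via bicyclic lactone adduct 9 (not isolated)
Conditions: 8 (2 equiv), degassed toluene, 80–100 °C, sealed tube, dark
Reagents that add atoms: none
Why: The electron-rich aryl ethynyl ether 7 (HOMO, largest coefficient on the terminal CH carbon) and the electron-poor 2-pyrone 8 (LUMO, largest coefficient at C6, which is β to the ester and vinylogous to the lactone carbonyl) combine in an inverse-electron-demand Diels–Alder reaction, the closest known reaction type being the cycloaddition of methyl coumalate with enol ethers, ketene acetals and heteroatom-substituted alkynes that ends in para-substituted benzoates. The terminal alkyne carbon bonds to C6 and the oxygen-bearing carbon to C3 of the pyrone in a concerted but asynchronous suprafacial addition, so that ring B of unit 2 is closed as a six-membered carbocycle by two intermolecular C–C bonds (C5'''–C6''' and C3'''–C4''') in the bridged lactone 9. Because the dienophile is an alkyne, 9 is a bicyclo[2.2.2]octadiene that expels CO2 by retro-(4+2) fragmentation at the reaction temperature and gives the arene 10 directly, without an oxidation or elimination step. No stereocentre remains, since both bridgehead carbons of 9 become aromatic. The step needs para over meta regioselectivity, which the matched polarisation of ynol ether and coumalate should provide, and it needs the cycloaddition to outrun self-condensation of 7, which the two flanking benzyloxy groups, an excess of the stable pyrone and a temperature at or below 100 °C are meant to secure. The diaryl ether at a carbon flanked by two oxygenated positions thus arises without any C–O coupling on the hindered ring.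

Step 6
Reactants: 11 2,4,6-trihydroxyacetophenone
Product: 12 1-[2,4-bis(benzyloxy)-6-hydroxyphenyl]ethan-1-one
Conditions: BnBr (2.1 equiv), K2CO3, DMF, rt
Reagents that add atoms: benzyl bromide, BrCc1ccccc1
Why: Williamson benzylation should stop at the bis-ether because the last hydroxyl is held in a hydrogen bond to the ketone.

Step 7
Reactants: 10 methyl 4-[2,6-bis(benzyloxy)-4-(methoxymethoxy)phenoxy]benzoate; 12 1-[2,4-bis(benzyloxy)-6-hydroxyphenyl]ethan-1-one
Product: 13 1-[2,4-bis(benzyloxy)-6-hydroxyphenyl]-3-{4-[2,6-bis(benzyloxy)-4-(methoxymethoxy)phenoxy]phenyl}propane-1,3-dione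
Conditions: LiN(SiMe3)2 (4 equiv), THF, −78 °C to rt; AcOH quench
Reagents that add atoms: none
Why: Crossed Claisen condensation: the dilithium phenoxide–enolate of 12 should be acylated at carbon by the non-enolisable methyl benzoate 10, and deprotonation of the 1,3-diketone drives the equilibrium (the ester variant of the Baker–Venkataraman diketone synthesis).

Step 8
Reactants: 13 the 1,3-diketone
Product: 14 5,7-bis(benzyloxy)-2-{4-[2,6-bis(benzyloxy)-4-hydroxyphenoxy]phenyl}-4H-chromen-4-one
Conditions: conc. HCl (cat.), MeOH/THF, 50 °C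
Reagents that add atoms: none
Why: Acid-catalysed cyclodehydration of the 2-hydroxyaryl 1,3-diketone (6-exo-trig addition of the phenol to the aryl ketone carbonyl, then loss of water) closes ring C of the flavone, and the same acid cleaves the MOM acetal by methanolysis while the benzyl ethers should stay.

Step 9
Reactants: 14 the flavone phenol
Product: 15 5,7-bis(benzyloxy)-2-{4-[2,6-bis(benzyloxy)-4-hydroxy-3-iodophenoxy]phenyl}-4H-chromen-4-one
Conditions: N-iodosuccinimide (1.0 equiv), MeCN/CH2Cl2, −20 to 0 °C, dark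
Reagents that add atoms: N-iodosuccinimide, O=C1CCC(=O)N1I
Why: Electrophilic aromatic iodination should go ortho to the only free phenol (its para position is blocked by the aryloxy group and its two ortho positions are equivalent), whereas ring A of the flavone is deactivated by the pyranone carbonyl.

Step 10
Reactants: 15 the iodophenol
Product: 17 2-{4-[3-acetyl-2,6-bis(benzyloxy)-4-hydroxyphenoxy]phenyl}-5,7-bis(benzyloxy)-4H-chromen-4-one, via 1-ethoxyvinyl arene 16 (not isolated)
Conditions: Bu3SnC(OEt)=CH2 (1.5 equiv), Pd(PPh3)4 (5 mol%), dioxane, 95 °C; then 1 M HCl, THF, rt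
Reagents that add atoms: tributyl(1-ethoxyvinyl)stannane, CCCC[Sn](CCCC)(CCCC)C(=C)OCC; water, O
Why: Stille coupling with the acetyl-anion equivalent followed by hydrolysis of the enol ether should give the ortho-hydroxyacetophenone under neutral and then mildly acidic conditions that spare the benzyl ethers and the flavone.

Step 11
Reactants: 17 the ortho-hydroxyacetophenone
Product: 19 5,7-bis(benzyloxy)-6-{4-[5,7-bis(benzyloxy)-4-oxo-4H-chromen-2-yl]phenoxy}-4H-chromen-4-one, via enaminone 18 (not isolated)
Conditions: Me2NCH(OMe)2 (4 equiv), toluene, 95 °C; then conc. HCl, CH2Cl2, rt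
Reagents that add atoms: N,N-dimethylformamide dimethyl acetal, COC(OC)N(C)C
Why: Condensation of the methyl ketone with the amide acetal gives the enaminone, and acid-induced 6-endo-trig addition of the ortho phenol with loss of dimethylamine closes the chromone; only the hydroxyl para to the diaryl ether oxygen is free, so the aryloxy group must end up on C6 and not on C8.

Step 12
Reactants: 19 the chromone–flavone; 20 4-(benzyloxy)phenylboronic acid
Product: 21 (2S)-5,7-bis(benzyloxy)-2-[4-(benzyloxy)phenyl]-6-{4-[5,7-bis(benzyloxy)-4-oxo-4H-chromen-2-yl]phenoxy}-2,3-dihydro-4H-chromen-4-one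
Conditions: 20 (3 equiv), [Rh(OH)(cod)]2 (3 mol%, cod = 1,5-cyclooctadiene), (S)-MeO-F12-BIPHEP (6.6 mol%; (S)-6,6'-dimethoxy-2,2'-bis[bis(3,4,5-trifluorophenyl)phosphino]-1,1'-biphenyl), toluene/H2O 10:1, 40 °C
Reagents that add atoms: none
Why: Hayashi–Miyaura 1,4-addition: the aryl–rhodium species formed by transmetalation inserts the C2=C3 bond of the chromone part of 19 (the 2-aryl-substituted enone of the flavone part is too hindered to insert) and water protonates the rhodium enolate; C2 is set by the (S)-biaryl bisphosphine, which by the quadrant model that holds for (S)-BINAP with 2-cyclohexenone should deliver the aryl group to the face that gives the 2S flavanone.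

Step 13
Reactants: 21 the pentabenzyl ether
Product: 22 (2S)-5,7-dihydroxy-6-{4-[5,7-dihydroxy-4-oxo-4H-chromen-2-yl]phenoxy}-2-(4-hydroxyphenyl)-2,3-dihydro-4H-chromen-4-one (target)
Conditions: H2 (1 atm), 10% Pd/C, THF/MeOH, rt, stopped at the calculated uptake
Reagents that add atoms: none
Why: Hydrogenolysis of the five benzyl aryl ethers under neutral conditions should free all phenols; C2 cannot epimerise without base, and the flavone double bond and the C2–O1 bond are expected to react more slowly than the O-benzyl groups.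

**Compound list**

1 | 3,5-bis(benzyloxy)phenol | Oc1cc(OCc2ccccc2)cc(OCc2ccccc2)c1 | starting material
2 | 2,6-bis(benzyloxy)-1,4-benzoquinone | O=C1C=C(OCc2ccccc2)C(=O)C(OCc2ccccc2)=C1 | intermediate
3 | 2,6-bis(benzyloxy)benzene-1,4-diol | Oc1cc(OCc2ccccc2)c(O)c(OCc2ccccc2)c1 | intermediate
4 | 2,6-bis(benzyloxy)-4-(methoxymethoxy)phenol | COCOc1cc(OCc2ccccc2)c(O)c(OCc2ccccc2)c1 | intermediate
5 | trichloroethylene | ClC=C(Cl)Cl | starting material
6 | 1,3-bis(benzyloxy)-2-{[(E)-1,2-dichloroethenyl]oxy}-5-(methoxymethoxy)benzene | Cl/C=C(/Cl)Oc1c(OCc2ccccc2)cc(OCOC)cc1OCc1ccccc1 | intermediate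
7 | 1,3-bis(benzyloxy)-2-(ethynyloxy)-5-(methoxymethoxy)benzene | C#COc1c(OCc2ccccc2)cc(OCOC)cc1OCc1ccccc1 | intermediate
8 | methyl coumalate (methyl 2-oxo-2H-pyran-5-carboxylate) | COC(=O)c1ccc(=O)oc1 | starting material
9 | methyl 8-[2,6-bis(benzyloxy)-4-(methoxymethoxy)phenoxy]-3-oxo-2-oxabicyclo[2.2.2]octa-5,7-diene-6-carboxylate (racemic) | O=C1OC2C=C(Oc3c(OCc4ccccc4)cc(OCOC)cc3OCc3ccccc3)C1C=C2C(=O)OC | intermediate
10 | methyl 4-[2,6-bis(benzyloxy)-4-(methoxymethoxy)phenoxy]benzoate | COC(=O)c1ccc(Oc2c(OCc3ccccc3)cc(OCOC)cc2OCc2ccccc2)cc1 | intermediate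
11 | 2,4,6-trihydroxyacetophenone | CC(=O)c1c(O)cc(O)cc1O | starting material
12 | 1-[2,4-bis(benzyloxy)-6-hydroxyphenyl]ethan-1-one | CC(=O)c1c(O)cc(OCc2ccccc2)cc1OCc1ccccc1 | intermediate
13 | 1-[2,4-bis(benzyloxy)-6-hydroxyphenyl]-3-{4-[2,6-bis(benzyloxy)-4-(methoxymethoxy)phenoxy]phenyl}propane-1,3-dione | O=C(CC(=O)c1ccc(Oc2c(OCc3ccccc3)cc(OCOC)cc2OCc2ccccc2)cc1)c1c(O)cc(OCc2ccccc2)cc1OCc1ccccc1 | intermediate
14 | 5,7-bis(benzyloxy)-2-{4-[2,6-bis(benzyloxy)-4-hydroxyphenoxy]phenyl}-4H-chromen-4-one | O=c1cc(-c2ccc(Oc3c(OCc4ccccc4)cc(O)cc3OCc3ccccc3)cc2)oc2cc(OCc3ccccc3)cc(OCc3ccccc3)c12 | intermediate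
15 | 5,7-bis(benzyloxy)-2-{4-[2,6-bis(benzyloxy)-4-hydroxy-3-iodophenoxy]phenyl}-4H-chromen-4-one | O=c1cc(-c2ccc(Oc3c(OCc4ccccc4)cc(O)c(I)c3OCc3ccccc3)cc2)oc2cc(OCc3ccccc3)cc(OCc3ccccc3)c12 | intermediate
16 | 5,7-bis(benzyloxy)-2-{4-[2,6-bis(benzyloxy)-3-(1-ethoxyethenyl)-4-hydroxyphenoxy]phenyl}-4H-chromen-4-one | C=C(OCC)c1c(O)cc(OCc2ccccc2)c(Oc2ccc(-c3cc(=O)c4c(OCc5ccccc5)cc(OCc5ccccc5)cc4o3)cc2)c1OCc1ccccc1 | intermediate
17 | 2-{4-[3-acetyl-2,6-bis(benzyloxy)-4-hydroxyphenoxy]phenyl}-5,7-bis(benzyloxy)-4H-chromen-4-one | CC(=O)c1c(O)cc(OCc2ccccc2)c(Oc2ccc(-c3cc(=O)c4c(OCc5ccccc5)cc(OCc5ccccc5)cc4o3)cc2)c1OCc1ccccc1 | intermediate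
18 | 2-{4-[2,6-bis(benzyloxy)-3-[(E)-3-(dimethylamino)prop-2-enoyl]-4-hydroxyphenoxy]phenyl}-5,7-bis(benzyloxy)-4H-chromen-4-one | CN(C)/C=C/C(=O)c1c(O)cc(OCc2ccccc2)c(Oc2ccc(-c3cc(=O)c4c(OCc5ccccc5)cc(OCc5ccccc5)cc4o3)cc2)c1OCc1ccccc1 | intermediate
19 | 5,7-bis(benzyloxy)-6-{4-[5,7-bis(benzyloxy)-4-oxo-4H-chromen-2-yl]phenoxy}-4H-chromen-4-one | O=c1ccoc2cc(OCc3ccccc3)c(Oc3ccc(-c4cc(=O)c5c(OCc6ccccc6)cc(OCc6ccccc6)cc5o4)cc3)c(OCc3ccccc3)c12 | intermediate
20 | 4-(benzyloxy)phenylboronic acid | OB(O)c1ccc(OCc2ccccc2)cc1 | starting material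
21 | (2S)-5,7-bis(benzyloxy)-2-[4-(benzyloxy)phenyl]-6-{4-[5,7-bis(benzyloxy)-4-oxo-4H-chromen-2-yl]phenoxy}-2,3-dihydro-4H-chromen-4-one | O=C1C[C@@H](c2ccc(OCc3ccccc3)cc2)Oc2cc(OCc3ccccc3)c(Oc3ccc(-c4cc(=O)c5c(OCc6ccccc6)cc(OCc6ccccc6)cc5o4)cc3)c(OCc3ccccc3)c21 | intermediate
22 | (2S)-5,7-dihydroxy-6-{4-[5,7-dihydroxy-4-oxo-4H-chromen-2-yl]phenoxy}-2-(4-hydroxyphenyl)-2,3-dihydro-4H-chromen-4-one | O=C1C[C@@H](c2ccc(O)cc2)Oc2cc(O)c(Oc3ccc(-c4cc(=O)c5c(O)cc(O)cc5o4)cc3)c(O)c21 | target

**Step count**

Total step count: 13. Longest linear sequence: 12 steps (steps 1–5 and 7–13, from compound 1).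

**Steps most likely to fail**

Step 5 (key cycloaddition). The ynol ether 7 may oligomerise or be hydrated faster than it adds to the pyrone, or the cycloaddition may need a temperature at which 7 does not survive; partial loss of para regiocontrol is a lesser risk. The fallback sets out from phenol 4 and forms the diaryl ether by a copper-catalysed Ullmann-type O-arylation with methyl 4-iodobenzoate (CuI 10 mol%, picolinic acid 20 mol%, K3PO4, DMSO, 90 °C), a protocol that tolerates ortho,ortho'-disubstituted phenols. It comes back to the route at compound 10 and bypasses steps 3 to 5.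

Step 12 (asymmetric 1,4-addition). Insertion into the electron-rich, 5-substituted chromone may be slower than protodeboronation of 20, or facial discrimination may be insufficient. The fallback sets out from acetophenone 17 and closes the ring by an organocatalytic oxa-Michael reaction instead:
- C-carboxylation of the dilithium phenoxide–enolate (LiN(SiMe3)2 3.3 equiv, di-tert-butyl dicarbonate, THF, −78 °C, AcOH quench) should give tert-butyl 3-[2,4-bis(benzyloxy)-3-{4-[5,7-bis(benzyloxy)-4-oxo-4H-chromen-2-yl]phenoxy}-6-hydroxyphenyl]-3-oxopropanoate F1.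
- Knoevenagel condensation with 4-(benzyloxy)benzaldehyde (piperidine/AcOH cat., toluene, 4 Å sieves) should give tert-butyl 2-[2,4-bis(benzyloxy)-3-{4-[5,7-bis(benzyloxy)-4-oxo-4H-chromen-2-yl]phenoxy}-6-hydroxybenzoyl]-3-[4-(benzyloxy)phenyl]prop-2-enoate F2.
- A bifunctional 9-amino-9-deoxy-epi-cinchona 3,5-bis(trifluoromethyl)phenyl thiourea (10 mol%, toluene, −25 °C), in the pseudoenantiomeric form that delivers the 2S series, should close the ring by intramolecular oxa-Michael addition to tert-butyl (2S)-5,7-bis(benzyloxy)-2-[4-(benzyloxy)phenyl]-6-{4-[5,7-bis(benzyloxy)-4-oxo-4H-chromen-2-yl]phenoxy}-4-oxo-3,4-dihydro-2H-chromene-3-carboxylate F3, which is not isolated.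
- TsOH in toluene at 80 °C in the same flask removes the tert-butyl ester and the carboxyl group, and the sequence comes back to the route at compound 21.

Step 13 (global hydrogenolysis). The flavone C2''=C3'' bond may be saturated, or the benzylic C2–O1 bond of the flavanone cleaved, before all five benzyl ethers are gone. The fallback sets out from compound 21 and removes the benzyl groups by Lewis-acid dealkylation with a cation scavenger (BCl3 10 equiv, pentamethylbenzene 15 equiv, CH2Cl2, −78 °C, MeOH quench). It comes back to the route at compound 22.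

**Further compounds**

F0 | step 5 | none | none
F1 | step 12 | tert-butyl 3-[2,4-bis(benzyloxy)-3-{4-[5,7-bis(benzyloxy)-4-oxo-4H-chromen-2-yl]phenoxy}-6-hydroxyphenyl]-3-oxopropanoate | CC(C)(C)OC(=O)CC(=O)c1c(O)cc(OCc2ccccc2)c(Oc2ccc(-c3cc(=O)c4c(OCc5ccccc5)cc(OCc5ccccc5)cc4o3)cc2)c1OCc1ccccc1
F2 | step 12 | tert-butyl 2-[2,4-bis(benzyloxy)-3-{4-[5,7-bis(benzyloxy)-4-oxo-4H-chromen-2-yl]phenoxy}-6-hydroxybenzoyl]-3-[4-(benzyloxy)phenyl]prop-2-enoate (E/Z mixture) | CC(C)(C)OC(=O)C(=Cc1ccc(OCc2ccccc2)cc1)C(=O)c1c(O)cc(OCc2ccccc2)c(Oc2ccc(-c3cc(=O)c4c(OCc5ccccc5)cc(OCc5ccccc5)cc4o3)cc2)c1OCc1ccccc1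
F3 | step 12 | tert-butyl (2S)-5,7-bis(benzyloxy)-2-[4-(benzyloxy)phenyl]-6-{4-[5,7-bis(benzyloxy)-4-oxo-4H-chromen-2-yl]phenoxy}-4-oxo-3,4-dihydro-2H-chromene-3-carboxylate (C3 epimers) | O=C1C(C(=O)OC(C)(C)C)[C@@H](c2ccc(OCc3ccccc3)cc2)Oc2cc(OCc3ccccc3)c(Oc3ccc(-c4cc(=O)c5c(OCc6ccccc6)cc(OCc6ccccc6)cc5o4)cc3)c(OCc3ccccc3)c21
F0 | step 13 | none | none
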